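## The problem

The target 28 is a dearomatised acylphloroglucinol. Ring A (C4a, C5, C6, C7, C8, C8a) is a cyclohexadienone that exists as a vinylogous acid across O5–C5–C6–C7–O7. It is fused through C4a/C8a to ring B, a cis-2,3-dimethyl-dihydropyran-4-one. C6 carries a 3-substituted hexanoic acid chain; the quaternary C8 carries a prenyl group and a (2,2-dimethyl-3-isopropenylcyclobutyl)methyl arm.

The six stereocentres fall into four groups that cannot direct one another: the cis pair C2 (R)/C3 (S), the side-chain carbon (S), C8 (R), and the cis pair on the cyclobutane (1S,3R). Only inside a pair can one centre control the other, so each group needs its own source of asymmetry.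

The cis arrangement at C2/C3 is the less stable one and is lost by enolisation at C3 or by retro-oxa-Michael opening. The prenyl group beside the enol and the isopropenylcyclobutane do not tolerate strong acid. C8a of the alkoxy-enedione is open to nucleophiles. On the phloroglucinol ring, C6 versus C8 and O5 versus O7 must be decided before aromaticity is given up.

The feature that makes the key step possible: both substituents on C8 begin with a CH2 group and can be grown from allyl groups, and C8 is next to the enolic oxygen on C7. An 8,8-diallyl precursor therefore has no stereocentre at C8. O7 can reach the inner carbon of either allyl group through a five-membered ring, so marking one allyl group creates the centre.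

## Retrosynthesis

**Acid and isopropenyl group (28 ⇒ 27 ⇒ 26).** The acid is carried as methyl ester 27. The C–H bond at the isopropenyl-bearing ring carbon is cut next, back to the tertiary allylic carbonate 26, to be formed by hydride delivery to a π-allylpalladium complex. This is preferred to a Wittig homologation and methylenation, which would expose the C3 centre to basic ylides twice. The forward step must place hydride on the ring terminus of the allyl unit, on the face away from the CH2 arm.

**Prenyl group and unmasking (26 ⇒ 24 + 25 ⇒ 23).** The prenyl double bond is cut by cross-metathesis to the allyl compound 24 and 2-methylbut-2-ene 25. Doing this before the palladium step removes the terminal alkene that a palladium hydride could isomerise. Compound 24 comes from iodoether 23 by reductive elimination, which returns both the allyl group and the vinylogous acid.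

**Isopropenyl carbon–carbon bond (23 ⇒ 20 + 21).** The bond between the ring and the isopropenyl group is cut to cyclobutanone 20 and isopropenylmagnesium bromide 21. The strained ketone is the most electrophilic carbonyl in 20, so a 1,2-addition can be selective; the alkoxide 22 is trapped as its carbonate in the same flask.

**Cyclobutane (20 ⇒ 14 + 17).** The ring bonds CH2–C(=O) and CH–CMe2 are cut together, giving the free allyl group of 14 and the isobutyramide 17 of a C2-symmetric pyrrolidine. The amide is activated to keteniminium salt 18; cycloaddition gives iminium salt 19, which is hydrolysed. C8 is too remote to control the new ring carbon, so the chiral amine must. Amide 17 comes from amine 15 and acid chloride 16.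

**C8 (14 ⇒ 13), the key cut.** The O7–CH bond and the C–I bond of the iodomethyl-dihydrofuran ring are cut, giving the 8,8-diallyl vinylogous acid 13. The precursor loses a ring, two stereocentres and, above all, the need for any control at C8. The forward reaction must choose one of two diastereotopic allyl groups under catalyst control.

**Geminal allyl groups (13 ⇒ 10 + 11).** Both C8–allyl bonds are cut to the aromatic chromanone 10 and allyl methyl carbonate 11, passing through the mono-allyl phenol 12. C6 already carries the side chain, so C8 is the only free ring carbon and no stereocentre is made.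

**Lactone as regiochemical lock (10 ⇒ 9).** The ester of 10 is reconnected to O5 as the aryl lactone of 9. In the lactone, O5 is blocked and C8 is free, which fixes where the acyl group and ring B must go. The forward step is a transesterification that must not epimerise C3.

**Ring B (9 ⇒ 8 ⇒ 6 + 7).** The O1–C2 bond is cut by a retro-oxa-Michael step to the o-tigloylphenol 8, and the aryl–acyl bond is cut to dihydrocoumarin 6 and tigloyl chloride 7. In 8 the only hydroxyl ortho to the acyl group is the one para to the side-chain carbon, so closure has one direction. A chiral amine catalyst must set C2 and, through kinetic protonation, the cis C3.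

**Side-chain centre and arene (6 ⇒ 3 ⇒ 1 + 2).** The C4–H bond of 6 is cut to coumarin 3, a substrate for asymmetric conjugate reduction. Compound 3 is the Pechmann product of phloroglucinol 1 and ethyl 3-oxohexanoate 2; the symmetry of 1 allows one product only.

## Roads not taken

**Alternative 1:** The cyclobutane is cut first, by the same keteniminium cycloaddition, but on the simplest substrate: C-allylphloroglucinol triacetate A1 and a chiral keteniminium salt would give the arylmethyl cyclobutanone A2.
- Merits: the cycloaddition runs on a robust arene with no Lewis-basic dienone and can be done early and on scale. In this respect it is better than step 9 of the chosen route, which performs the same reaction on a delicate intermediate.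
- Weak points: C8 must later be made quaternary by dearomative prenylation of a ring that already carries the cyclobutylmethyl arm. The two faces of that ring differ only through a remote, freely rotating substituent, so there is no lever for control at C8. The acid-labile isopropenylcyclobutane, or its ketone precursor, would also have to pass through Pechmann and Friedel–Crafts conditions.
- Comparison: the chosen plan accepts the harder cycloaddition and in return sets C8 in a dedicated step, with the cyclobutane appearing only after all strongly acidic steps.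

**Alternative 2:** The C6–CH(propyl) bond and the lactone O–acyl bond are cut. The symmetric trione A3, with both C8 substituents in place, would react with (E)-hex-2-enal A4 under a chiral triazolium carbene and a quinone oxidant. The enol carbon adds to the β-carbon of the acyl azolium and the enol oxygen closes the lactone, giving enol lactone A5.
- Merits: two stereocentres (side chain and, by the choice of flank, C8) are set in one catalytic step. The reaction class is better precedented than the key step chosen here, and the plan is more convergent.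
- Weak points: the catalyst must tell the two flanks apart by reading a quaternary carbon whose substituents are both CH2–CH units that differ only further out. Ring B must then be built on the dearomatised core, where acylation and closure face the O-regiochemistry problem with no lactone lock. A3 itself requires a hindered cyclobutylmethyl alkylation.
- Comparison: the chosen plan distinguishes two identical allyl groups directly on the prochiral carbon with the neighbouring enol oxygen as internal nucleophile, and fixes ring B and the side-chain centre earlier by independent catalytic steps.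

**Alternative 3:** The C8a–O1 bond is cut. The alkoxide of the syn-aldol fluoro ketone A6 would displace the ortho fluoride to give the protected chromanone A7.
- Merits: both ring B centres come from an aldol reaction and are carried over with retention. This is a more secure source of the cis pair than the kinetic protonation relied on in step 4.
- Weak points: a β-hydroxy ketone under base can undergo retro-aldol cleavage, dehydration and C3 epimerisation. The arene is activated only by the ortho ketone. The road solves ring B alone: the side chain would still have to be placed at C6 rather than C8 of a symmetric-looking diol, and C8 is untouched.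
- Comparison: better for ring B in isolation; the chosen plan uses a catalytic closure on a substrate that already carries the side chain and the regiochemical lock, and is shorter overall.

Key step: step 7

Remark on stereochemical sense: each chiral controller (ligand in step 2, alkaloid in step 4, acid in step 7, amine 15) is written as the antipode expected by analogy to give the configuration shown; all are available in both hands (quinidine for quinine), so a reversed sense is corrected by exchange.

Remark on the iodoether: the CH–O carbon is drawn as one epimer in 14 to 23; both epimers give 24.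

Remark on numbering: C2 to C8a refer to the chromanone numbering of 28, unless a systematic name is given.

## Route

Step 1
Reactants: 1 phloroglucinol; 2 ethyl 3-oxohexanoate
Product: 3 5,7-dihydroxy-4-propyl-2H-chromen-2-one
Conditions: conc. H2SO4, 0 °C → rt
Reagents that add atoms: none
Why: Pechmann condensation; hydroxyalkylation of the symmetric triol by the β-keto ester, lactonisation and dehydration give the 4-propylcoumarin as the only possible isomer.

Step 2
Reactants: 3 5,7-dihydroxy-4-propyl-2H-chromen-2-one
Product: 6 (4S)-5,7-dihydroxy-4-propyl-3,4-dihydro-2H-chromen-2-one, via bis-silylated coumarin 4 (not isolated), via bis-silylated lactone 5 (not isolated)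
Conditions: Cu(OAc)2·H2O (3 mol %), (R)-DTBM-SEGPHOS (3.3 mol %), (EtO)2MeSiH (5 equiv), t-BuOH (1.2 equiv), THF, 0 °C → rt; then 1 M HCl
Reagents that add atoms: none
Why: Ligand-controlled asymmetric copper hydride conjugate reduction of a coumarin; hydride adds to C4 on the face chosen by the bisphosphine and tert-butanol protonates the copper enolate, setting C4 (S). The phenols are silylated in the flask by excess silane and freed by the acid work-up.

Step 3
Reactants: 6 (4S)-5,7-dihydroxy-4-propyl-3,4-dihydro-2H-chromen-2-one; 7 (E)-2-methylbut-2-enoyl chloride (tigloyl chloride)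
Product: 8 (4S)-5,7-dihydroxy-8-[(2E)-2-methylbut-2-enoyl]-4-propyl-3,4-dihydro-2H-chromen-2-one
Conditions: AlCl3 (3 equiv), PhNO2/CH2Cl2, 0 °C → rt
Reagents that add atoms: none
Why: Friedel–Crafts acylation; C8 (one ortho and one para hydroxyl) is expected to react before C6, which lies between two aluminium-bound oxygens, the same pattern that directs acylation of the parent coumarin to C8. Low temperature keeps the enone from closing to racemic chromanone.

Step 4
Reactants: 8 (4S)-5,7-dihydroxy-8-[(2E)-2-methylbut-2-enoyl]-4-propyl-3,4-dihydro-2H-chromen-2-one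
Product: 9 (4S,8R,9S)-5-hydroxy-8,9-dimethyl-4-propyl-3,4,8,9-tetrahydro-2H,10H-pyrano[2,3-f]chromene-2,10-dione
Conditions: (−)-quinine (10 mol %), chlorobenzene, rt
Reagents that add atoms: none
Why: Cinchona-alkaloid-catalysed intramolecular oxa-Michael addition of an o-tigloylphenol; the 7-hydroxyl adds to the β-carbon within a chiral ion pair (sets C8 of 9, R) and the enol is protonated kinetically (sets C9, S), giving the cis-dimethyl ring. Only this hydroxyl is ortho to the acyl group, so ring B closes in one direction.

Step 5
Reactants: 9 (4S,8R,9S)-5-hydroxy-8,9-dimethyl-4-propyl-3,4,8,9-tetrahydro-2H,10H-pyrano[2,3-f]chromene-2,10-dione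
Product: 10 methyl (3S)-3-[(2R,3S)-5,7-dihydroxy-2,3-dimethyl-4-oxo-3,4-dihydro-2H-chromen-6-yl]hexanoate
Conditions: HCl (1.25 M in MeOH), 0 °C → rt; solid NaHCO3, concentrate below 30 °C; used crude
Reagents that add atoms: methanol, CO
Why: Acid-catalysed transesterification of an aryl lactone; the freed phenol is held by a hydrogen bond to the C4 ketone, which favours the open ester, and acid avoids the enolate that would epimerise C3.

Step 6
Reactants: 10 methyl (3S)-3-[(2R,3S)-5,7-dihydroxy-2,3-dimethyl-4-oxo-3,4-dihydro-2H-chromen-6-yl]hexanoate; 11 allyl methyl carbonate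
Product: 13 methyl (3S)-3-[(2R,3S)-5-hydroxy-2,3-dimethyl-4,7-dioxo-8,8-di(prop-2-en-1-yl)-3,4,7,8-tetrahydro-2H-chromen-6-yl]hexanoate, via mono-allyl phenol 12 (not isolated)
Conditions: Pd(PPh3)4 (5 mol %), 11 (2.2 equiv), THF, 0 → 40 °C
Reagents that add atoms: none
Why: Tsuji–Trost C-allylation of an acylphloroglucinol; the π-allylpalladium complex first substitutes the only free ring carbon (C8, giving 12) and then adds again at C8 with loss of aromaticity, the product being a stable vinylogous acid. C6 is shielded by its secondary alkyl group, O-allyl ethers return through the π-allyl complex, and no stereocentre is formed.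

Step 7
Reactants: 13 methyl (3S)-3-[(2R,3S)-5-hydroxy-2,3-dimethyl-4,7-dioxo-8,8-di(prop-2-en-1-yl)-3,4,7,8-tetrahydro-2H-chromen-6-yl]hexanoate
Product: 14 methyl (3S)-3-[(2R,3S,8S,9aR)-8-(iodomethyl)-2,3-dimethyl-4,5-dioxo-9a-(prop-2-en-1-yl)-2,3,4,5,8,9-hexahydro-9aH-furo[2,3-h]chromen-6-yl]hexanoate (O7 joined to the inner carbon of one allyl group; second allyl group free on C8, which is position 9a of the tricycle)
Conditions: N-iodosuccinimide (1.05 equiv), (R)-3,3′-bis(2,4,6-triisopropylphenyl)-1,1′-binaphthyl-2,2′-diyl hydrogen phosphate (10 mol %), 4 Å sieves, toluene, −60 °C, dark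
Reagents that add atoms: N-iodosuccinimide, O=C1CCC(=O)N1I
Why: Proposed new method: the phosphoric acid is expected to bind the vinylogous acid of 13 through its P=O/P–OH pair and to pass iodine from N-iodosuccinimide to one allyl alkene, after which O7 opens the iodonium ion anti at its inner carbon while the C5 hydroxyl gives up its proton, leaving the cross-conjugated vinylogous ester of 14. The closest known reactions are the iodoetherification of C-allyl 1,3-diketones to 2-(iodomethyl)dihydrofurans and catalyst-controlled desymmetrising halolactonisations of α,α-diallyl carboxylic acids, of which this is the vinylogous counterpart. The dihydrofuran ring closes in the 5-exo-trig mode, the Markovnikov opening of a terminal iodonium ion. C8 becomes stereogenic only through the choice between the two allyl groups, which lie on opposite faces of the planar ring A; that choice is made by the chiral acid, since the ring B and side-chain centres are too remote to bias it. The CH–O carbon follows from the alkene face attacked and is left uncontrolled, because step 11 removes it. The step needs group selectivity and a single cyclisation; the latter is secured because 14 has no enol hydroxyl left beside the second allyl group and C6, being fully substituted, cannot be iodinated irreversibly. Low temperature and a non-polar solvent are chosen to hold back the uncatalysed pathway.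

Step 8
Reactants: 15 (2R,5R)-2,5-dimethylpyrrolidine; 16 2-methylpropanoyl chloride
Product: 17 1-[(2R,5R)-2,5-dimethylpyrrolidin-1-yl]-2-methylpropan-1-one
Conditions: aq. NaOH, CH2Cl2, 0 °C → rt
Reagents that add atoms: none
Why: Schotten–Baumann acylation of a secondary amine; no stereocentre is touched.

Step 9
Reactants: 14 iodoether (free allyl group on C8); 17 1-[(2R,5R)-2,5-dimethylpyrrolidin-1-yl]-2-methylpropan-1-one
Product: 20 methyl (3S)-3-[(2R,3S,8S,9aR)-9a-{[(1R)-2,2-dimethyl-3-oxocyclobutyl]methyl}-8-(iodomethyl)-2,3-dimethyl-4,5-dioxo-2,3,4,5,8,9-hexahydro-9aH-furo[2,3-h]chromen-6-yl]hexanoate, via keteniminium triflate 18 (not isolated), via cyclobutaniminium triflate 19 (not isolated)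
Conditions: 17 (1.5 equiv), Tf2O (1.4 equiv), 2,4,6-collidine (1.6 equiv), ClCH2CH2Cl, −20 °C → rt; then 14, rt → 45 °C; then aq. NaHCO3, rt
Reagents that add atoms: water, O
Why: Keteniminium–alkene [2+2] cycloaddition; the central carbon of 18 bonds to the terminal CH2 of the allyl group and its CMe2 carbon to the inner CH, and iminium salt 19 is hydrolysed to the ketone. The C2-symmetric pyrrolidine shields one face of approach and is relied on to set the new ring carbon (1R), since C8 is too far away. 18 is preformed so that no free anhydride meets the dienone.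

Step 10
Reactants: 20 cyclobutanone; 21 isopropenylmagnesium bromide
Product: 23 methyl (3S)-3-[(2R,3S,8S,9aR)-8-(iodomethyl)-9a-{[(1R,3R)-3-[(methoxycarbonyl)oxy]-2,2-dimethyl-3-(prop-1-en-2-yl)cyclobutyl]methyl}-2,3-dimethyl-4,5-dioxo-2,3,4,5,8,9-hexahydro-9aH-furo[2,3-h]chromen-6-yl]hexanoate, via tertiary cyclobutanol 22 (not isolated)
Conditions: 21 (1.3 equiv), LaCl3·2LiCl (1.0 equiv), THF, −78 °C; then ClCO2Me (3 equiv), −78 → 0 °C
Reagents that add atoms: methyl chloroformate, COC(=O)Cl
Why: Lanthanide-promoted Grignard 1,2-addition, selective at −78 °C for the strained cyclobutanone over the vinylogous-ester carbonyls and the ester; attack anti to the ring CH2 arm gives the alkoxide of 22, which is acylated in the flask because the hindered tertiary alcohol would be hard to acylate later. The carbinol configuration is erased in step 13.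

Step 11
Reactants: 23 iodoether carbonate
Product: 24 methyl (3S)-3-[(2R,3S,8R)-5-hydroxy-8-{[(1R,3R)-3-[(methoxycarbonyl)oxy]-2,2-dimethyl-3-(prop-1-en-2-yl)cyclobutyl]methyl}-2,3-dimethyl-4,7-dioxo-8-(prop-2-en-1-yl)-3,4,7,8-tetrahydro-2H-chromen-6-yl]hexanoate
Conditions: Zn dust, AcOH, THF, 0 °C → rt
Reagents that add atoms: none
Why: Reductive β-elimination of a β-iodo ether by zinc; the leaving group is a vinylogous carboxylate, so the allyl group and the C5/C7 vinylogous acid return under conditions that leave the tertiary carbonate alone. Both CH–O epimers converge here.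

Step 12
Reactants: 24 allyl carbonate; 25 2-methylbut-2-ene
Product: 26 methyl (3S)-3-[(2R,3S,8R)-5-hydroxy-8-{[(1R,3R)-3-[(methoxycarbonyl)oxy]-2,2-dimethyl-3-(prop-1-en-2-yl)cyclobutyl]methyl}-2,3-dimethyl-8-(3-methylbut-2-en-1-yl)-4,7-dioxo-3,4,7,8-tetrahydro-2H-chromen-6-yl]hexanoate
Conditions: second-generation Grubbs catalyst (5 mol %), 25 (excess), CH2Cl2, 40 °C
Reagents that add atoms: none
Why: Olefin cross-metathesis of a monosubstituted alkene with 2-methylbut-2-ene; the 1,1-disubstituted alkene beside the fully substituted carbinol carbon cannot engage the ruthenium carbene.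

Step 13
Reactants: 26 prenyl carbonate
Product: 27 methyl (3S)-3-[(2R,3S,8R)-8-{[(1S,3R)-2,2-dimethyl-3-(prop-1-en-2-yl)cyclobutyl]methyl}-5-hydroxy-2,3-dimethyl-8-(3-methylbut-2-en-1-yl)-4,7-dioxo-3,4,7,8-tetrahydro-2H-chromen-6-yl]hexanoate
Conditions: Pd(OAc)2 (5 mol %), P(n-Bu)3 (5 mol %), HCO2H (3 equiv), Et3N (4 equiv), THF, rt → 40 °C
Reagents that add atoms: none
Why: Palladium-catalysed formate hydrogenolysis of a tertiary allylic carbonate (trialkylphosphine variant that gives terminal alkenes); ionisation to the π-allyl complex is followed by hydride transfer from bound formate to the more substituted ring terminus. Hydride arrives on the ring face away from the CH2 arm, as nucleophiles do with 3-substituted cyclobutanones, so the isopropenyl group ends cis to the arm (3R). Excess formate outruns the enolate as a nucleophile, and the prenyl alkene cannot be isomerised.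

Step 14
Reactants: 27 methyl ester
Product: 28 (3S)-3-[(2R,3S,8R)-8-{[(1S,3R)-2,2-dimethyl-3-(prop-1-en-2-yl)cyclobutyl]methyl}-5-hydroxy-2,3-dimethyl-8-(3-methylbut-2-en-1-yl)-4,7-dioxo-3,4,7,8-tetrahydro-2H-chromen-6-yl]hexanoic acid
Conditions: LiOH (4 equiv), THF/H2O, 0 °C → rt; then 0.5 M HCl to pH 3 at 0 °C, immediate extraction
Reagents that add atoms: lithium hydroxide, [Li+].[OH-]
Why: Saponification; the vinylogous acid is deprotonated first, and the anion lowers the acidity of C3–H and the electrophilicity of C8a, so the cis ring B should survive. Cold, brief acidification avoids cyclisation of the prenyl group onto the enol.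

## Compound list

1 | phloroglucinol (benzene-1,3,5-triol) | Oc1cc(O)cc(O)c1 | starting material
2 | ethyl 3-oxohexanoate | CCCC(=O)CC(=O)OCC | starting material
3 | 5,7-dihydroxy-4-propyl-2H-chromen-2-one | CCCC1=CC(=O)Oc2cc(O)cc(O)c12 | intermediate
4 | 5,7-bis[diethoxy(methyl)silyloxy]-4-propyl-2H-chromen-2-one | CCCC1=CC(=O)Oc2cc(O[Si](C)(OCC)OCC)cc(O[Si](C)(OCC)OCC)c12 | intermediate
5 | (4S)-5,7-bis[diethoxy(methyl)silyloxy]-4-propyl-3,4-dihydro-2H-chromen-2-one | CCC[C@H]1CC(=O)Oc2cc(O[Si](C)(OCC)OCC)cc(O[Si](C)(OCC)OCC)c12 | intermediate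
6 | (4S)-5,7-dihydroxy-4-propyl-3,4-dihydro-2H-chromen-2-one | CCC[C@H]1CC(=O)Oc2cc(O)cc(O)c12 | intermediate
7 | (E)-2-methylbut-2-enoyl chloride | C/C=C(\C)C(Cl)=O | starting material
8 | (4S)-5,7-dihydroxy-8-[(2E)-2-methylbut-2-enoyl]-4-propyl-3,4-dihydro-2H-chromen-2-one | CCC[C@H]1CC(=O)Oc2c(C(=O)/C(C)=C/C)c(O)cc(O)c12 | intermediate
9 | (4S,8R,9S)-5-hydroxy-8,9-dimethyl-4-propyl-3,4,8,9-tetrahydro-2H,10H-pyrano[2,3-f]chromene-2,10-dione | CCC[C@H]1CC(=O)Oc2c3C(=O)[C@@H](C)[C@@H](C)Oc3cc(O)c12 | intermediate
10 | methyl (3S)-3-[(2R,3S)-5,7-dihydroxy-2,3-dimethyl-4-oxo-3,4-dihydro-2H-chromen-6-yl]hexanoate | CCC[C@@H](CC(=O)OC)c1c(O)cc2O[C@H](C)[C@H](C)C(=O)c2c1O | intermediate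
11 | allyl methyl carbonate | C=CCOC(=O)OC | starting material
12 | methyl (3S)-3-[(2R,3S)-5,7-dihydroxy-2,3-dimethyl-4-oxo-8-(prop-2-en-1-yl)-3,4-dihydro-2H-chromen-6-yl]hexanoate | CCC[C@@H](CC(=O)OC)c1c(O)c(CC=C)c2O[C@H](C)[C@H](C)C(=O)c2c1O | intermediate
13 | methyl (3S)-3-[(2R,3S)-5-hydroxy-2,3-dimethyl-4,7-dioxo-8,8-di(prop-2-en-1-yl)-3,4,7,8-tetrahydro-2H-chromen-6-yl]hexanoate | C=CCC2(CC=C)C(=O)C([C@@H](CCC)CC(=O)OC)=C(O)C3=C2O[C@H](C)[C@H](C)C3=O | intermediate
14 | methyl (3S)-3-[(2R,3S,8S,9aR)-8-(iodomethyl)-2,3-dimethyl-4,5-dioxo-9a-(prop-2-en-1-yl)-2,3,4,5,8,9-hexahydro-9aH-furo[2,3-h]chromen-6-yl]hexanoate | C=CC[C@@]2(C[C@@H](CI)O4)C4=C([C@@H](CCC)CC(=O)OC)C(=O)C3=C2O[C@H](C)[C@H](C)C3=O | intermediate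
15 | (2R,5R)-2,5-dimethylpyrrolidine | C[C@@H]1CC[C@@H](C)N1 | starting material
16 | 2-methylpropanoyl chloride | CC(C)C(Cl)=O | starting material
17 | 1-[(2R,5R)-2,5-dimethylpyrrolidin-1-yl]-2-methylpropan-1-one | CC(C)C(=O)N1[C@H](C)CC[C@H]1C | intermediate
18 | (2R,5R)-2,5-dimethyl-1-(2-methylprop-1-en-1-ylidene)pyrrolidin-1-ium trifluoromethanesulfonate | CC(C)=C=[N+]1[C@H](C)CC[C@H]1C.[O-]S(=O)(=O)C(F)(F)F | intermediate
19 | (2R,5R)-2,5-dimethylpyrrolidinium iminium triflate of ketone 20 (C=N+ in place of C=O) | C[C@@H]5CC[C@@H](C)[N+]5=C1C[C@@H](C[C@@]2(C[C@@H](CI)O4)C4=C([C@@H](CCC)CC(=O)OC)C(=O)C3=C2O[C@H](C)[C@H](C)C3=O)C1(C)C.[O-]S(=O)(=O)C(F)(F)F | intermediate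
20 | methyl (3S)-3-[(2R,3S,8S,9aR)-9a-{[(1R)-2,2-dimethyl-3-oxocyclobutyl]methyl}-8-(iodomethyl)-2,3-dimethyl-4,5-dioxo-2,3,4,5,8,9-hexahydro-9aH-furo[2,3-h]chromen-6-yl]hexanoate | O=C1C[C@@H](C[C@@]2(C[C@@H](CI)O4)C4=C([C@@H](CCC)CC(=O)OC)C(=O)C3=C2O[C@H](C)[C@H](C)C3=O)C1(C)C | intermediate
21 | isopropenylmagnesium bromide | C=C(C)[Mg]Br | starting material
22 | methyl (3S)-3-[(2R,3S,8S,9aR)-9a-{[(1R,3R)-3-hydroxy-2,2-dimethyl-3-(prop-1-en-2-yl)cyclobutyl]methyl}-8-(iodomethyl)-2,3-dimethyl-4,5-dioxo-2,3,4,5,8,9-hexahydro-9aH-furo[2,3-h]chromen-6-yl]hexanoate (formed as its magnesium alkoxide) | C=C(C)[C@]1(O)C[C@@H](C[C@@]2(C[C@@H](CI)O4)C4=C([C@@H](CCC)CC(=O)OC)C(=O)C3=C2O[C@H](C)[C@H](C)C3=O)C1(C)C | intermediate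
23 | methyl (3S)-3-[(2R,3S,8S,9aR)-8-(iodomethyl)-9a-{[(1R,3R)-3-[(methoxycarbonyl)oxy]-2,2-dimethyl-3-(prop-1-en-2-yl)cyclobutyl]methyl}-2,3-dimethyl-4,5-dioxo-2,3,4,5,8,9-hexahydro-9aH-furo[2,3-h]chromen-6-yl]hexanoate | C=C(C)[C@]1(OC(=O)OC)C[C@@H](C[C@@]2(C[C@@H](CI)O4)C4=C([C@@H](CCC)CC(=O)OC)C(=O)C3=C2O[C@H](C)[C@H](C)C3=O)C1(C)C | intermediate
24 | methyl (3S)-3-[(2R,3S,8R)-5-hydroxy-8-{[(1R,3R)-3-[(methoxycarbonyl)oxy]-2,2-dimethyl-3-(prop-1-en-2-yl)cyclobutyl]methyl}-2,3-dimethyl-4,7-dioxo-8-(prop-2-en-1-yl)-3,4,7,8-tetrahydro-2H-chromen-6-yl]hexanoate | C=C(C)[C@]1(OC(=O)OC)C[C@@H](C[C@@]2(CC=C)C(=O)C([C@@H](CCC)CC(=O)OC)=C(O)C3=C2O[C@H](C)[C@H](C)C3=O)C1(C)C | intermediate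
25 | 2-methylbut-2-ene | CC=C(C)C | starting material
26 | methyl (3S)-3-[(2R,3S,8R)-5-hydroxy-8-{[(1R,3R)-3-[(methoxycarbonyl)oxy]-2,2-dimethyl-3-(prop-1-en-2-yl)cyclobutyl]methyl}-2,3-dimethyl-8-(3-methylbut-2-en-1-yl)-4,7-dioxo-3,4,7,8-tetrahydro-2H-chromen-6-yl]hexanoate | C=C(C)[C@]1(OC(=O)OC)C[C@@H](C[C@@]2(CC=C(C)C)C(=O)C([C@@H](CCC)CC(=O)OC)=C(O)C3=C2O[C@H](C)[C@H](C)C3=O)C1(C)C | intermediate
27 | methyl (3S)-3-[(2R,3S,8R)-8-{[(1S,3R)-2,2-dimethyl-3-(prop-1-en-2-yl)cyclobutyl]methyl}-5-hydroxy-2,3-dimethyl-8-(3-methylbut-2-en-1-yl)-4,7-dioxo-3,4,7,8-tetrahydro-2H-chromen-6-yl]hexanoate | C=C(C)[C@H]1C[C@@H](C[C@@]2(CC=C(C)C)C(=O)C([C@@H](CCC)CC(=O)OC)=C(O)C3=C2O[C@H](C)[C@H](C)C3=O)C1(C)C | intermediate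
28 | (3S)-3-[(2R,3S,8R)-8-{[(1S,3R)-2,2-dimethyl-3-(prop-1-en-2-yl)cyclobutyl]methyl}-5-hydroxy-2,3-dimethyl-8-(3-methylbut-2-en-1-yl)-4,7-dioxo-3,4,7,8-tetrahydro-2H-chromen-6-yl]hexanoic acid (CNP0364345.1) | C=C(C)[C@H]1C[C@@H](C[C@@]2(CC=C(C)C)C(=O)C([C@@H](CCC)CC(=O)O)=C(O)C3=C2O[C@H](C)[C@H](C)C3=O)C1(C)C | target

## Step count and least certain steps

Total step count: 14. Longest linear sequence: 13 steps (steps 1 to 7 and 9 to 14); step 8 is a one-step side branch.

**Step 7 (key step, proposed new method).** Most likely failure: too little discrimination between the two allyl groups, because an uncatalysed iodocyclisation of the acidic substrate competes and the remote centres give no help. Fallback: setting out from 13, iodine and NaHCO3 in acetonitrile, the standard iodoetherification of C-allyl 1,3-diketones, would give 14 together with its C8 epimer F1. The two are diastereomers and would be separated by chromatography; F1 would be returned to 13 with zinc and acetic acid and resubmitted. The fallback rejoins the route at 14.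

**Step 9.** Most likely failure: poor facial selection on a monosubstituted alkene far from any stereocentre, or capture of keteniminium ion 18 by the Lewis-basic carbonyl oxygen of the vinylogous ester. Fallback: setting out from 14, the achiral tetramethylketeniminium ion, generated without anhydride from 1-chloro-N,N,2-trimethylprop-1-en-1-amine and ZnCl2 in CH2Cl2, would add to the allyl group to give the dimethyliminium salt F2 and its ring epimer. Aqueous hydrolysis would give 20 and the epimeric ketone F3, to be separated by chromatography. The fallback rejoins the route at 20.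

**Step 3.** Most likely failure: acylation at C6 instead of C8, or premature unselective closure of ring B under the Lewis acid. Fallback: setting out from 3, for which acylation at C8 is established, tigloylation with 7 and AlCl3 would give the tigloylcoumarin F4, and quinine-catalysed closure the chromanone-coumarin F5. The copper hydride catalyst of step 2 with excess silane would then reduce both the lactone alkene and the ketone to the chromanol F6, and oxidation of the benzylic alcohol with Dess–Martin periodinane would rejoin the route at 9.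

**Step 13.** Most likely failure: hydride delivery to the CH2 terminus of the π-allyl complex, giving an isopropylidenecyclobutane, or elimination to a diene. Fallback: setting out from 20, a Wittig reaction with (1-methoxyethylidene)triphenylphosphorane would give the enol ether F7, and aqueous oxalic acid the methyl ketone F8, the cis isomer being expected after equilibration through the enol. Zinc and acetic acid would reopen the iodoether to F9, methylenation with the Zn/CH2Br2/TiCl4 reagent would give the isopropenyl compound F10, and cross-metathesis with 25 as in step 12 would rejoin the route at 27.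

**Step 6.** Most likely failure: O-allylation that does not revert, or allylation at C6 beside the side chain. Fallback: setting out from 10, allyl bromide and K2CO3 in acetone would give the 7-allyl ether F11. Thermal Claisen rearrangement (1,2-dichlorobenzene, 170 °C) can deliver the allyl group only to C8 and would give 12 as an isolated compound. One equivalent of 11 with Pd(PPh3)4 would then perform the dearomative allylation and rejoin the route at 13.

**Step 2.** Most likely failure: inhibition of the copper catalyst by the free phenols, or over-reduction of the aryl lactone. Fallback: setting out from 3, tert-butyldimethylsilyl chloride and imidazole would give the bis-silyl ether F12, the same copper hydride reduction the protected lactone F13, and HF·pyridine would rejoin the route at 6.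

## Further compounds

F1 | step 7 | C8 epimer of 14 (the other allyl group cyclised) | C=CC[C@]2(C[C@H](CI)O4)C4=C([C@@H](CCC)CC(=O)OC)C(=O)C3=C2O[C@H](C)[C@H](C)C3=O
F2 | step 9 | N,N-dimethyliminium chloride of ketone 20 | C[N+](C)=C1C[C@@H](C[C@@]2(C[C@@H](CI)O4)C4=C([C@@H](CCC)CC(=O)OC)C(=O)C3=C2O[C@H](C)[C@H](C)C3=O)C1(C)C.[Cl-]
F3 | step 9 | epimer of 20 at the cyclobutane CH carbon | O=C1C[C@H](C[C@@]2(C[C@@H](CI)O4)C4=C([C@@H](CCC)CC(=O)OC)C(=O)C3=C2O[C@H](C)[C@H](C)C3=O)C1(C)C
F4 | step 3 | 5,7-dihydroxy-8-[(2E)-2-methylbut-2-enoyl]-4-propyl-2H-chromen-2-one | CCCC1=CC(=O)Oc2c(C(=O)/C(C)=C/C)c(O)cc(O)c12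
F5 | step 3 | (8R,9S)-5-hydroxy-8,9-dimethyl-4-propyl-8,9-dihydro-2H,10H-pyrano[2,3-f]chromene-2,10-dione | CCCC1=CC(=O)Oc2c3C(=O)[C@@H](C)[C@@H](C)Oc3cc(O)c12
F6 | step 3 | C10 alcohol of 9 (10-hydroxy in place of 10-oxo; C10 epimer immaterial) | CCC[C@H]1CC(=O)Oc2c3[C@H](O)[C@@H](C)[C@@H](C)Oc3cc(O)c12
F7 | step 13 | 1-methoxyethylidene enol ether of ketone 20 | COC(C)=C1C[C@@H](C[C@@]2(C[C@@H](CI)O4)C4=C([C@@H](CCC)CC(=O)OC)C(=O)C3=C2O[C@H](C)[C@H](C)C3=O)C1(C)C
F8 | step 13 | cis-3-acetyl-2,2-dimethylcyclobutyl analogue of 20 (iodoether intact) | CC(=O)[C@H]1C[C@@H](C[C@@]2(C[C@@H](CI)O4)C4=C([C@@H](CCC)CC(=O)OC)C(=O)C3=C2O[C@H](C)[C@H](C)C3=O)C1(C)C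
F9 | step 13 | methyl ketone with allyl group and vinylogous acid restored | CC(=O)[C@H]1C[C@@H](C[C@@]2(CC=C)C(=O)C([C@@H](CCC)CC(=O)OC)=C(O)C3=C2O[C@H](C)[C@H](C)C3=O)C1(C)C
F10 | step 13 | 8-allyl analogue of 27 | C=C(C)[C@H]1C[C@@H](C[C@@]2(CC=C)C(=O)C([C@@H](CCC)CC(=O)OC)=C(O)C3=C2O[C@H](C)[C@H](C)C3=O)C1(C)C
F11 | step 6 | methyl (3S)-3-[(2R,3S)-5-hydroxy-2,3-dimethyl-4-oxo-7-(prop-2-en-1-yloxy)-3,4-dihydro-2H-chromen-6-yl]hexanoate | CCC[C@@H](CC(=O)OC)c1c(OCC=C)cc2O[C@H](C)[C@H](C)C(=O)c2c1O
F12 | step 2 | 5,7-bis(tert-butyldimethylsilyloxy)-4-propyl-2H-chromen-2-one | CCCC1=CC(=O)Oc2cc(O[Si](C)(C)C(C)(C)C)cc(O[Si](C)(C)C(C)(C)C)c12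
F13 | step 2 | (4S)-5,7-bis(tert-butyldimethylsilyloxy)-4-propyl-3,4-dihydro-2H-chromen-2-one | CCC[C@H]1CC(=O)Oc2cc(O[Si](C)(C)C(C)(C)C)cc(O[Si](C)(C)C(C)(C)C)c12
A1 | alternative 1 | 2-(prop-2-en-1-yl)benzene-1,3,5-triyl triacetate | C=CCc1c(OC(C)=O)cc(OC(C)=O)cc1OC(C)=O
A2 | alternative 1 | 2-{[(1R)-2,2-dimethyl-3-oxocyclobutyl]methyl}benzene-1,3,5-triyl triacetate | O=C1C[C@@H](Cc2c(OC(C)=O)cc(OC(C)=O)cc2OC(C)=O)C1(C)C
A3 | alternative 2 | 2-{[(1S,3R)-2,2-dimethyl-3-(prop-1-en-2-yl)cyclobutyl]methyl}-2-(3-methylbut-2-en-1-yl)cyclohexane-1,3,5-trione | C=C(C)[C@H]1C[C@@H](CC2(CC=C(C)C)C(=O)CC(=O)CC2=O)C1(C)C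
A4 | alternative 2 | (E)-hex-2-enal | CCC/C=C/C=O
A5 | alternative 2 | enol lactone with C8 and the side-chain centre set (dihydropyranone fused across C5–C6 of the cyclohexanedione) | C=C(C)[C@H]1C[C@@H](C[C@@]2(CC=C(C)C)C(=O)C4=C(OC(=O)C[C@@H]4CCC)CC2=O)C1(C)C
A6 | alternative 3 | (2S,3R)-1-[2,4-bis(benzyloxy)-6-fluorophenyl]-3-hydroxy-2-methylbutan-1-one | O[C@H](C)[C@H](C)C(=O)c1c(F)cc(OCc2ccccc2)cc1OCc1ccccc1
A7 | alternative 3 | (2R,3S)-5,7-bis(benzyloxy)-2,3-dimethylchroman-4-one | c1ccccc1COc1cc(OCc4ccccc4)c2c(c1)O[C@H](C)[C@H](C)C2=O
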